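Cuts, in retrosynthetic order: both O-benzyl groups; the lactone C2-O1 acyl bond, with C5 extended back to a propenyl group; the C3-C4 bond; last, one benzylic C-C bond in each half.
Enabling feature: in the oxolan-2-one ring, C3 (quaternary; OH, the C2 carbonyl, the syringyl CH2) is bonded directly to C4 (veratryl CH2), and C5, the ring OCH2, can be carried as an alkene CH. The opened ring is therefore a γ,δ-unsaturated α-alkoxy acid, the product type of an ester-enolate Claisen rearrangement.
Forward: both arenes are bought and each aryl-C3 half is built by one C-C coupling (glycolate enolate benzylation; alkynyl-benzyl coupling followed by cis semihydrogenation). The halves are tied as an allylic ester and a [3,3] shift makes C3-C4.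
The butyrolactone, the only new ring, closes last, after the propenyl group has been cut down to CH2OH; hydrogenolysis then frees both hydroxyl groups.
Stereochemistry: the one bought centre, that of (S)-but-3-yn-2-ol, is relayed to C4 through a chair with the Z alkene, and the chelated Z ketene acetal sets C3 relative to C4. The racemic α-centre of the acid half is erased on enolisation, and the carbinol centre leaves with the cleaved propenyl group.

Key step: step 10

Assumption: (S)-but-3-yn-2-ol is taken as available in high enantiomeric purity, since it is the only source of absolute configuration in the route.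

Step 1
Reactants: 1 syringaldehyde (4-hydroxy-3,5-dimethoxybenzaldehyde)
Product: 2 4-(benzyloxy)-3,5-dimethoxybenzaldehyde
Conditions: BnBr, K2CO3, DMF, 60 °C
Reagents that add atoms: benzyl bromide, BrCc1ccccc1
Why: Williamson ether synthesis, in which the phenoxide (made more acidic by the para formyl group) displaces bromide by SN2 and the resulting benzyl ether masks the phenol until the last step.

Step 2
Reactants: 2 4-(benzyloxy)-3,5-dimethoxybenzaldehyde
Product: 3 [4-(benzyloxy)-3,5-dimethoxyphenyl]methanol
Conditions: NaBH4, MeOH, 0 °C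
Reagents that add atoms: none
Why: Borohydride reduction of the aryl aldehyde to the primary benzylic alcohol is fast and leaves the three aryl ethers untouched.

Step 3
Reactants: 3 [4-(benzyloxy)-3,5-dimethoxyphenyl]methanol
Product: 4 4-(benzyloxy)-3,5-dimethoxybenzyl bromide
Conditions: PBr3, CH2Cl2, 0 °C
Reagents that add atoms: phosphorus tribromide, BrP(Br)Br
Why: Bromination of a primary benzylic alcohol with PBr3 (phosphite ester, then SN2 by bromide) runs cold and spares the benzyl and methyl aryl ethers.

Step 4
Reactants: 5 methyl 2-(benzyloxy)acetate; 4 4-(benzyloxy)-3,5-dimethoxybenzyl bromide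
Product: 7 racemic methyl 2-(benzyloxy)-3-[4-(benzyloxy)-3,5-dimethoxyphenyl]propanoate, via lithium enolate 6 (not isolated)
Conditions: LiN(iPr)2, THF, −78 °C, 5 (1.5 equiv) added slowly; then DMPU, 4, −78 to −40 °C
Reagents that add atoms: none
Why: Ester enolate alkylation, in which the lithium enolate formed at −78 °C (where Claisen self-condensation and Wittig rearrangement of the benzyl ether are slow) is benzylated by the reactive SN2 electrophile 4 with DMPU as cosolvent, the new centre being left racemic on purpose because it is erased in step 10.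

Step 5
Reactants: 7 racemic methyl 2-(benzyloxy)-3-[4-(benzyloxy)-3,5-dimethoxyphenyl]propanoate
Product: 8 racemic 2-(benzyloxy)-3-[4-(benzyloxy)-3,5-dimethoxyphenyl]propanoic acid
Conditions: LiOH·H2O, THF/MeOH/H2O, rt; then 1 M HCl
Reagents that add atoms: lithium hydroxide, [Li+].[OH-]
Why: Saponification (acyl-oxygen cleavage by hydroxide) of the unhindered methyl ester, to which the benzyl ethers and aryl methyl ethers are inert.

Step 6
Reactants: 9 3,4-dimethoxybenzyl alcohol
Product: 10 3,4-dimethoxybenzyl bromide
Conditions: PBr3, Et2O, 0 °C; used at once without purification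
Reagents that add atoms: phosphorus tribromide, BrP(Br)Br
Why: PBr3 bromination of the primary benzylic alcohol, with the labile electron-rich bromide carried straight into the coupling to avoid self-alkylation on storage.

Step 7
Reactants: 11 (S)-but-3-yn-2-ol; 10 3,4-dimethoxybenzyl bromide
Product: 13 (S)-5-(3,4-dimethoxyphenyl)pent-3-yn-2-ol, via dimagnesium alkoxide-acetylide 12 (not isolated)
Conditions: EtMgBr (2.1 equiv), THF, 0 °C to rt; then CuCl (10 mol %), 10, THF, 50 °C; 1 M HCl quench at 0 °C
Reagents that add atoms: none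
Why: Copper-catalysed coupling of an alkynyl Grignard reagent with a benzylic halide, in which the carbon-bound magnesium of 12 is passed to CuCl and the alkynylcopper displaces the benzylic bromide, while the magnesium alkoxide is too poor a nucleophile to compete and the carbinol centre is not involved.

Step 8
Reactants: 13 (S)-5-(3,4-dimethoxyphenyl)pent-3-yn-2-ol
Product: 14 (2S,3Z)-5-(3,4-dimethoxyphenyl)pent-3-en-2-ol
Conditions: H2 (1 atm), Pd/CaCO3 poisoned with Pb(OAc)2, quinoline, EtOAc, rt
Reagents that add atoms: none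
Why: Lindlar semihydrogenation adds H2 syn on the poisoned palladium surface and stops at the alkene, which gives the Z geometry that the chair of step 10 requires and leaves the carbinol centre untouched.

Step 9
Reactants: 8 racemic 2-(benzyloxy)-3-[4-(benzyloxy)-3,5-dimethoxyphenyl]propanoic acid; 14 (2S,3Z)-5-(3,4-dimethoxyphenyl)pent-3-en-2-ol
Product: 15 (2S,3Z)-5-(3,4-dimethoxyphenyl)pent-3-en-2-yl 2-(benzyloxy)-3-[4-(benzyloxy)-3,5-dimethoxyphenyl]propanoate (both epimers at the acyl α-carbon)
Conditions: DCC, DMAP (cat.), CH2Cl2, 0 °C to rt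
Reagents that add atoms: none
Why: Steglich esterification, in which the carbodiimide-activated acid is transferred by DMAP to the alcohol oxygen so that the carbinol C-O bond is never broken and its S configuration is retained, the epimer mixture at the acyl α-carbon being of no consequence.

Step 10
Reactants: 15 (2S,3Z)-5-(3,4-dimethoxyphenyl)pent-3-en-2-yl 2-(benzyloxy)-3-[4-(benzyloxy)-3,5-dimethoxyphenyl]propanoate (both epimers at the acyl α-carbon)
Product: 19 (2S,3S,4E)-2-(benzyloxy)-2-[4-(benzyloxy)-3,5-dimethoxybenzyl]-3-(3,4-dimethoxybenzyl)hex-4-enoic acid, via chelated lithium enolate 16 (not isolated), via silyl ketene acetal 17 (not isolated), via trimethylsilyl ester 18 (not isolated)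
Conditions: LiN(SiMe3)2 (1.3 equiv), THF, −78 °C; TMSCl/Et3N (premixed), −78 °C to rt, then 45 °C if needed; 1 M HCl work-up
Reagents that add atoms: none
Why: LiN(SiMe3)2 removes the ester α-proton of either epimer of 15 to give enolate 16, in which lithium is held between the enolate oxygen and the benzyloxy oxygen, so silylation gives one ketene acetal geometry (17, silyloxy cis to benzyloxy) whichever epimer entered; on warming, 17 undergoes a concerted suprafacial [3,3]-sigmatropic shift in which the bond between the former α-carbon and the distal alkene carbon forms as the allylic C-O bond breaks, giving silyl ester 18 and, after hydrolysis, acid 19. The closest known reaction type is the chelate-controlled Ireland-Claisen rearrangement of α-alkoxy esters (glycolates, lactates) of enantiopure secondary allylic alcohols. No ring is closed in this step; the six-membered array exists only as the chair transition state. The tertiary centre C3 of 19 is controlled by the (S)-carbinol centre, because 1,3-allylic strain against the Z-alkene substituent keeps the carbinol methyl pseudoequatorial, which fixes the alkene face that is attacked and makes the new alkene E, while the quaternary centre C2 is controlled by the ketene acetal geometry within the same chair, which places both arylmethyl groups pseudoaxial on the two bonding termini and the benzyloxy group pseudoequatorial, so that 2S,3S results. The step needs one ketene acetal geometry, chair over boat, one alkene face and deprotonation only at the ester α-carbon; these are secured by the chelating α-benzyloxy group, by the Z alkene next to the secondary carbinol, and by the far higher acidity of the ester α-proton compared with the skipped benzylic-allylic CH2, the enolate having no β leaving group.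

Step 11
Reactants: 19 (2S,3S,4E)-2-(benzyloxy)-2-[4-(benzyloxy)-3,5-dimethoxybenzyl]-3-(3,4-dimethoxybenzyl)hex-4-enoic acid
Product: 22 (3S,4S)-3-(benzyloxy)-3-[4-(benzyloxy)-3,5-dimethoxybenzyl]-4-(3,4-dimethoxybenzyl)oxolan-2-one, via secondary ozonide 20 (not isolated), via hydroxy acid 21 (not isolated)
Conditions: O3, CH2Cl2, −78 °C, Sudan Red 7B as end-point indicator; then NaBH4, MeOH, −78 °C to rt; then 1 M HCl, rt (TsOH cat. in CH2Cl2 if ring closure is incomplete)
Reagents that add atoms: ozone, O=[O+][O-]
Why: Ozonolysis of the 1,2-disubstituted alkene, which reacts far faster than the alkoxyarenes, followed by borohydride reduction of the ozonide straight to the primary alcohol (so that no epimerisable aldehyde is isolated) and acid-promoted 5-exo-trig lactonisation of the γ-hydroxy acid, favoured by the fully substituted α-carbon, closes the ring without touching either stereocentre.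

Step 12
Reactants: 22 (3S,4S)-3-(benzyloxy)-3-[4-(benzyloxy)-3,5-dimethoxybenzyl]-4-(3,4-dimethoxybenzyl)oxolan-2-one
Product: 23 (3S,4S)-4-(3,4-dimethoxybenzyl)-3-hydroxy-3-(4-hydroxy-3,5-dimethoxybenzyl)oxolan-2-one (CNP0553772.1)
Conditions: H2 (1-3 bar), Pd(OH)2/C, EtOAc/MeOH, rt
Reagents that add atoms: none
Why: Catalytic hydrogenolysis cleaves the benzylic C-O bonds of the aryl benzyl ether and of the hindered tertiary benzyl ether, while the lactone, the aryl methyl ethers and the non-benzylic C3-O bond are inert, so both stereocentres survive.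

Compound list
1 | syringaldehyde (4-hydroxy-3,5-dimethoxybenzaldehyde) | COc1cc(C=O)cc(OC)c1O | starting material
2 | 4-(benzyloxy)-3,5-dimethoxybenzaldehyde | COc1cc(C=O)cc(OC)c1OCc1ccccc1 | intermediate
3 | [4-(benzyloxy)-3,5-dimethoxyphenyl]methanol | COc1cc(CO)cc(OC)c1OCc1ccccc1 | intermediate
4 | 4-(benzyloxy)-3,5-dimethoxybenzyl bromide | BrCc1cc(OC)c(OCc2ccccc2)c(OC)c1 | intermediate
5 | methyl 2-(benzyloxy)acetate | COC(=O)COCc1ccccc1 | starting material
6 | lithium enolate of 5 (lithium on oxygen, cis to the benzyloxy group) | [Li]O/C(OC)=C\OCc1ccccc1 | intermediate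
7 | racemic methyl 2-(benzyloxy)-3-[4-(benzyloxy)-3,5-dimethoxyphenyl]propanoate | COC(=O)C(Cc1cc(OC)c(OCc2ccccc2)c(OC)c1)OCc1ccccc1 | intermediate
8 | racemic 2-(benzyloxy)-3-[4-(benzyloxy)-3,5-dimethoxyphenyl]propanoic acid | OC(=O)C(Cc1cc(OC)c(OCc2ccccc2)c(OC)c1)OCc1ccccc1 | intermediate
9 | 3,4-dimethoxybenzyl alcohol | COc1ccc(CO)cc1OC | starting material
10 | 3,4-dimethoxybenzyl bromide | COc1ccc(CBr)cc1OC | intermediate
11 | (S)-but-3-yn-2-ol | C#C[C@H](C)O | starting material
12 | dimagnesium alkoxide-acetylide of 11 (BrMg on the alkyne carbon and on oxygen) | Br[Mg]C#C[C@H](C)O[Mg]Br | intermediate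
13 | (S)-5-(3,4-dimethoxyphenyl)pent-3-yn-2-ol | COc1ccc(CC#C[C@H](C)O)cc1OC | intermediate
14 | (2S,3Z)-5-(3,4-dimethoxyphenyl)pent-3-en-2-ol | COc1ccc(C/C=C\[C@H](C)O)cc1OC | intermediate
15 | (2S,3Z)-5-(3,4-dimethoxyphenyl)pent-3-en-2-yl 2-(benzyloxy)-3-[4-(benzyloxy)-3,5-dimethoxyphenyl]propanoate (both epimers at the acyl α-carbon) | COc1ccc(C/C=C\[C@H](C)OC(=O)C(Cc2cc(OC)c(OCc3ccccc3)c(OC)c2)OCc2ccccc2)cc1OC | intermediate
16 | chelated lithium enolate of 15 (lithium on the enolate oxygen, cis to the benzyloxy group; S carbinol and Z alkene unchanged) | [Li]O/C(O[C@@H](C)/C=C\Cc1ccc(OC)c(OC)c1)=C(\OCc1ccccc1)Cc1cc(OC)c(OCc2ccccc2)c(OC)c1 | intermediate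
17 | Z trimethylsilyl ketene acetal of 15 (silyloxy cis to benzyloxy; S carbinol and Z alkene unchanged) | C[Si](C)(C)O/C(O[C@@H](C)/C=C\Cc1ccc(OC)c(OC)c1)=C(\OCc1ccccc1)Cc1cc(OC)c(OCc2ccccc2)c(OC)c1 | intermediate
18 | trimethylsilyl ester of acid 19 | COc1ccc(C[C@H]([C@@](OCc2ccccc2)(Cc2cc(OC)c(OCc3ccccc3)c(OC)c2)C(=O)O[Si](C)(C)C)/C=C/C)cc1OC | intermediate
19 | (2S,3S,4E)-2-(benzyloxy)-2-[4-(benzyloxy)-3,5-dimethoxybenzyl]-3-(3,4-dimethoxybenzyl)hex-4-enoic acid | COc1ccc(C[C@H]([C@@](OCc2ccccc2)(Cc2cc(OC)c(OCc3ccccc3)c(OC)c2)C(=O)O)/C=C/C)cc1OC | intermediate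
20 | secondary ozonide of 19 (the propenyl C=C replaced by a 5-methyl-1,2,4-trioxolan-3-yl ring; the two chain stereocentres spatially unchanged, trioxolane carbons unassigned) | COc1ccc(C[C@H]([C@@](OCc2ccccc2)(Cc2cc(OC)c(OCc3ccccc3)c(OC)c2)C(=O)O)C2OOC(C)O2)cc1OC | intermediate
21 | (2S,3S)-2-(benzyloxy)-2-[4-(benzyloxy)-3,5-dimethoxybenzyl]-3-(3,4-dimethoxybenzyl)-4-hydroxybutanoic acid | COc1ccc(C[C@H]([C@@](OCc2ccccc2)(Cc2cc(OC)c(OCc3ccccc3)c(OC)c2)C(=O)O)CO)cc1OC | intermediate
22 | (3S,4S)-3-(benzyloxy)-3-[4-(benzyloxy)-3,5-dimethoxybenzyl]-4-(3,4-dimethoxybenzyl)oxolan-2-one | COc1ccc(C[C@H]2COC(=O)[C@]2(OCc2ccccc2)Cc2cc(OC)c(OCc3ccccc3)c(OC)c2)cc1OC | intermediate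
23 | (3S,4S)-4-(3,4-dimethoxybenzyl)-3-hydroxy-3-(4-hydroxy-3,5-dimethoxybenzyl)oxolan-2-one (CNP0553772.1) | COc1ccc(C[C@H]2COC(=O)[C@]2(O)Cc2cc(OC)c(O)c(OC)c2)cc1OC | target

Total step count: 12.
Longest linear sequence: 9 steps (steps 1, 2, 3, 4, 5, 9, 10, 11 and 12, from syringaldehyde 1); the other branch (steps 6, 7, 8) joins at step 9.

Steps most likely to fail

Step 10. The fully substituted ketene acetal may form without clean chelate control. Part of the material may also rearrange through a boat, because the pseudoaxial veratryl CH2 leans toward the silyloxy group. Either process would erode the selectivity at the quaternary carbon, and the crowded silyl ketene acetal could decompose before it rearranges. The fallback takes the syringyl CH2 out of the rearrangement and installs it afterwards. It sets out from 14, which is esterified with purchased 2-(benzyloxy)acetic acid (DCC, DMAP) to (2S,3Z)-5-(3,4-dimethoxyphenyl)pent-3-en-2-yl 2-(benzyloxy)acetate F1. The chelate-controlled Ireland-Claisen rearrangement of this simple glycolate (LiN(SiMe3)2, then TMSCl/Et3N, THF, −78 °C to rt) involves only a trisubstituted ketene acetal. It should give (2S,3S,4E)-2-(benzyloxy)-3-(3,4-dimethoxybenzyl)hex-4-enoic acid F2, with C3 fixed by the same chirality transfer. Ozonolysis, borohydride reduction and acidification as in step 11 would then give (3S,4S)-3-(benzyloxy)-4-(3,4-dimethoxybenzyl)oxolan-2-one F3. Deprotonation of F3 (LiN(SiMe3)2, THF, −78 °C) erases its α-centre, and the lactone enolate is alkylated with bromide 4 on the face away from the C4 arylmethyl group. This places the two arylmethyl groups trans and returns to the route at 22, before step 12.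

Step 7. The electron-rich benzylic bromide may undergo Wurtz-type homocoupling or decompose under the warm Grignard conditions. The skipped arylalkyne may also isomerise to an allene under base. The fallback avoids both the benzylic electrophile and the alkyne, and it bypasses step 8. It sets out from 11, which is silylated (TBSCl, imidazole, DMF) to (S)-tert-butyl(but-3-yn-2-yloxy)dimethylsilane F4. Iodination (N-iodosuccinimide, AgNO3 cat., acetone) gives (S)-tert-butyl[(4-iodobut-3-yn-2-yl)oxy]dimethylsilane F5. Diimide reduction (2-nitrobenzenesulfonyl hydrazide, Et3N, THF/iPrOH) gives (S,Z)-tert-butyl[(4-iodobut-3-en-2-yl)oxy]dimethylsilane F6. Bromide 10 is converted with Zn dust and LiCl in THF into (3,4-dimethoxybenzyl)zinc bromide F7. Negishi coupling of F6 with F7 (Pd(PPh3)4, THF, rt) proceeds with retention of alkene geometry and should give (S,Z)-tert-butyl{[5-(3,4-dimethoxyphenyl)pent-3-en-2-yl]oxy}dimethylsilane F8. Desilylation with Bu4NF in THF returns to the route at 14.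

Step 11. Ozone may over-oxidise the two alkoxyarene rings if the end point is overrun. The γ-hydroxy acid may also be reduced or cyclised incompletely. The fallback masks the acid and replaces ozone by an osmium-based cleavage that does not attack arenes. It sets out from 19, which is esterified (TMSCHN2, toluene/MeOH) to methyl (2S,3S,4E)-2-(benzyloxy)-2-[4-(benzyloxy)-3,5-dimethoxybenzyl]-3-(3,4-dimethoxybenzyl)hex-4-enoate F9. Lemieux-Johnson cleavage (OsO4 cat., NaIO4, 2,6-lutidine, dioxane/H2O) should give methyl (2S,3R)-2-(benzyloxy)-2-[4-(benzyloxy)-3,5-dimethoxybenzyl]-3-(3,4-dimethoxybenzyl)-4-oxobutanoate F10. Reduction with NaBH4 in MeOH at 0 °C gives methyl (2S,3S)-2-(benzyloxy)-2-[4-(benzyloxy)-3,5-dimethoxybenzyl]-3-(3,4-dimethoxybenzyl)-4-hydroxybutanoate F11. This hydroxy ester lactonises with loss of methanol (spontaneously or with TsOH cat.) and returns to the route at 22.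

Further compounds
F1 | step 10 | (2S,3Z)-5-(3,4-dimethoxyphenyl)pent-3-en-2-yl 2-(benzyloxy)acetate | COc1ccc(C/C=C\[C@H](C)OC(=O)COCc2ccccc2)cc1OC
F2 | step 10 | (2S,3S,4E)-2-(benzyloxy)-3-(3,4-dimethoxybenzyl)hex-4-enoic acid | COc1ccc(C[C@H]([C@H](OCc2ccccc2)C(=O)O)/C=C/C)cc1OC
F3 | step 10 | (3S,4S)-3-(benzyloxy)-4-(3,4-dimethoxybenzyl)oxolan-2-one | COc1ccc(C[C@H]2COC(=O)[C@H]2OCc2ccccc2)cc1OC
F4 | step 7 | (S)-tert-butyl(but-3-yn-2-yloxy)dimethylsilane | C#C[C@H](C)O[Si](C)(C)C(C)(C)C
F5 | step 7 | (S)-tert-butyl[(4-iodobut-3-yn-2-yl)oxy]dimethylsilane | IC#C[C@H](C)O[Si](C)(C)C(C)(C)C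
F6 | step 7 | (S,Z)-tert-butyl[(4-iodobut-3-en-2-yl)oxy]dimethylsilane | I/C=C\[C@H](C)O[Si](C)(C)C(C)(C)C
F7 | step 7 | (3,4-dimethoxybenzyl)zinc bromide | COc1ccc(C[Zn]Br)cc1OC
F8 | step 7 | (S,Z)-tert-butyl{[5-(3,4-dimethoxyphenyl)pent-3-en-2-yl]oxy}dimethylsilane | COc1ccc(C/C=C\[C@H](C)O[Si](C)(C)C(C)(C)C)cc1OC
F9 | step 11 | methyl (2S,3S,4E)-2-(benzyloxy)-2-[4-(benzyloxy)-3,5-dimethoxybenzyl]-3-(3,4-dimethoxybenzyl)hex-4-enoate | COc1ccc(C[C@H]([C@@](OCc2ccccc2)(Cc2cc(OC)c(OCc3ccccc3)c(OC)c2)C(=O)OC)/C=C/C)cc1OC
F10 | step 11 | methyl (2S,3R)-2-(benzyloxy)-2-[4-(benzyloxy)-3,5-dimethoxybenzyl]-3-(3,4-dimethoxybenzyl)-4-oxobutanoate | COc1ccc(C[C@H]([C@@](OCc2ccccc2)(Cc2cc(OC)c(OCc3ccccc3)c(OC)c2)C(=O)OC)C=O)cc1OC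
F11 | step 11 | methyl (2S,3S)-2-(benzyloxy)-2-[4-(benzyloxy)-3,5-dimethoxybenzyl]-3-(3,4-dimethoxybenzyl)-4-hydroxybutanoate | COc1ccc(C[C@H]([C@@](OCc2ccccc2)(Cc2cc(OC)c(OCc3ccccc3)c(OC)c2)C(=O)OC)CO)cc1OC
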